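## Retrosynthetic overview

- **Feature:** ring A carries its two hydroxyls on C1 and C3 and its only carbon substituent on C5, which is the oxygen pattern of a cyclohexane-1,3-dione. C5 and the arm CH2–CH(O)–CH3 together are four carbons in the pattern of 3-hydroxybutanal, with C5 as the former aldehyde carbon, and the route rests on this match.
- **Disconnections:** (a) the ester C–O bond between the ring A carbinol and the butanoate carbonyl gives alcohol 15 and acid 29. (b) In 15, arene ⇒ dione 10 ⇒ keto ester 8 ⇒ enone 5 + dimethyl malonate 6 (two C–C bonds, one ring).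
- **Enone 5:** it comes from methyl (R)-3-hydroxybutanoate 1 in three steps (silylation, iBu2AlH, Wittig), so the ring A carbinol centre is bought, not made.
- **Acid 29:** ring C is bought as methyl orsellinate 18. The central unit enters as mono-silylated (S)-butane-1,3-diol by Mitsunobu inversion, the oxopentyl arm comes from lateral lithiation and acylation with Weinreb amide 17 (again from 1), and the primary alcohol is then oxidised to the acid.
- **Ring order:** ring C is present from the start. Ring A is the only ring constructed, closed as a carbocycle in step 4 and aromatised in step 7, and one hydrogenolysis ends the route.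

Key step: step 4

Remark: all three carbinol centres of the target read as (R). Compounds 7 to 11 are carried as mixtures of epimers at the ring (or chain) carbons and of keto–enol tautomers and are drawn in one form, because aromatisation removes these elements.

## Route

Step 1
Reactants: 1 methyl (R)-3-hydroxybutanoate
Product: 2 methyl (R)-3-(tert-butyldimethylsilyloxy)butanoate
Conditions: TBSCl, imidazole, DMF, 0 °C to rt
Reagents that add atoms: tert-butyldimethylsilyl chloride, CC(C)(C)[Si](C)(C)Cl
Why: Imidazole-promoted silyl ether formation on a secondary alcohol breaks no bond at the (R) centre and should proceed cleanly.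

Step 2
Reactants: 2 methyl (R)-3-(tert-butyldimethylsilyloxy)butanoate
Product: 3 (R)-3-(tert-butyldimethylsilyloxy)butanal
Conditions: iBu2AlH (1.05 equiv), CH2Cl2, −78 °C; aq potassium sodium tartrate
Reagents that add atoms: none
Why: Partial ester reduction with iBu2AlH at low temperature should stop at the aldehyde, and the neutral work-up avoids β-elimination of the silyloxy group.

Step 3
Reactants: 3 (R)-3-(tert-butyldimethylsilyloxy)butanal; 4 1-(triphenylphosphoranylidene)propan-2-one
Product: 5 (R,E)-6-(tert-butyldimethylsilyloxy)hept-3-en-2-one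
Conditions: CH2Cl2, reflux
Reagents that add atoms: none
Why: The Wittig reaction of a ketone-stabilised ylide is (E)-selective, and the ylide is too weakly basic to eliminate the β-silyloxy group of the aldehyde.

Step 4
Reactants: 5 (R,E)-6-(tert-butyldimethylsilyloxy)hept-3-en-2-one; 6 dimethyl malonate
Product: 8 methyl 6-[(R)-2-(tert-butyldimethylsilyloxy)propyl]-2,4-dioxocyclohexane-1-carboxylate, via Michael adduct 7 (not isolated)
Conditions: 6 (1.2 equiv), NaOMe (1.1 equiv), MeOH, 0 °C; add 5, 0 °C to rt; then reflux; 1 M HCl to pH 4, 0 °C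
Reagents that add atoms: none
Why: Sodium dimethyl malonate adds to C4 of enone 5 (Michael addition) to give 7, proton exchange then delivers the enolate of the terminal methyl ketone carbon, which attacks one malonate ester carbonyl and expels methoxide (Claisen condensation of the Dieckmann kind), and the product is trapped as its delocalised tricarbonyl enolate, which pulls all the reversible steps forward. The closest known reaction type is the classical Michael–Claisen annulation of alk-3-en-2-ones with malonic esters that leads to 5-alkylcyclohexane-1,3-diones. The ring closes in a 6-(enolendo)-exo-trig mode, while the internal enolate of 7 could only form a four-membered ring and therefore does not compete. The two new ring centres C1 and C6 are not controlled (C1 is epimerisable and should settle trans to the side chain) and need not be, since both become sp2 carbons in step 7, and the (R) carbinol carbon has no acidic neighbour once the enone is consumed. The selectivity needed is 1,4-addition over deprotonation at C5 of 5 followed by E1cB loss of silyloxide from C6; it is secured by keeping 6 in excess over NaOMe so that little free methoxide is present, by adding 5 cold and heating only after it is consumed, and by a soft nucleophile meeting an unhindered (E)-enone. No regiochemical question arises, because after loss of the ester the dione is symmetric about its C2–C5 axis.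

Step 5
Reactants: 8 methyl 6-[(R)-2-(tert-butyldimethylsilyloxy)propyl]-2,4-dioxocyclohexane-1-carboxylate
Product: 10 5-[(R)-2-(tert-butyldimethylsilyloxy)propyl]cyclohexane-1,3-dione, via keto acid 9 (not isolated)
Conditions: 2 M aq NaOH, MeOH, 70 °C; 0 °C, 1 M HCl to pH 3–4; extract into toluene, 80 °C
Reagents that add atoms: none
Why: Saponification followed by thermal decarboxylation of the β-keto acid through a cyclic six-membered transition state should give the dione, the secondary silyl ether tolerating aqueous base and a brief, cold, mildly acidic work-up.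

Step 6
Reactants: 10 5-[(R)-2-(tert-butyldimethylsilyloxy)propyl]cyclohexane-1,3-dione
Product: 11 5-[(R)-2-(tert-butyldimethylsilyloxy)propyl]-1,3-bis(trimethylsilyloxy)cyclohexa-1,3-diene (used crude)
Conditions: TMSOTf (2.5 equiv), Et3N (4 equiv), Et2O, 0 °C to rt; dilute with pentane, decant from the ammonium salt, concentrate
Reagents that add atoms: trimethylsilyl trifluoromethanesulfonate, C[Si](C)(C)OS(=O)(=O)C(F)(F)F
Why: Double enol silylation of a 1,3-diketone with a silyl triflate and a tertiary amine is a known entry to 1,3-bis(silyloxy)-1,3-dienes, and the symmetry of 10 makes both possible second deprotonations lead to the same diene.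

Step 7
Reactants: 11 5-[(R)-2-(tert-butyldimethylsilyloxy)propyl]-1,3-bis(trimethylsilyloxy)cyclohexa-1,3-diene
Product: 13 5-[(R)-2-(tert-butyldimethylsilyloxy)propyl]benzene-1,3-diol, via bis(trimethylsilyl) aryl ether 12 (not isolated)
Conditions: DDQ (1.05 equiv), 2,4,6-collidine, CH2Cl2, 0 °C; filter; MeOH, citric acid (cat.), rt
Reagents that add atoms: none
Why: In this quinone dehydrogenation of a cyclohexa-1,3-diene, hydride abstraction from C5 gives a cation stabilised by both silyloxy groups, proton loss from C6 gives the arene, and mild methanolysis then cleaves only the labile aryl trimethylsilyl ethers and leaves the alkyl silyl ether in place.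

Step 8
Reactants: 13 5-[(R)-2-(tert-butyldimethylsilyloxy)propyl]benzene-1,3-diol
Product: 14 (R)-{[1-(3,5-bis(benzyloxy)phenyl)propan-2-yl]oxy}(tert-butyl)dimethylsilane
Conditions: BnBr (2.3 equiv), K2CO3, DMF, rt to 50 °C
Reagents that add atoms: benzyl bromide, BrCc1ccccc1
Why: Williamson etherification of both phenols with a carbonate base is standard for 5-alkylresorcinols and does not touch the silyl ether.

Step 9
Reactants: 14 (R)-{[1-(3,5-bis(benzyloxy)phenyl)propan-2-yl]oxy}(tert-butyl)dimethylsilane
Product: 15 (R)-1-[3,5-bis(benzyloxy)phenyl]propan-2-ol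
Conditions: Bu4NF, THF, rt
Reagents that add atoms: none
Why: Fluoride-induced desilylation cleaves only the Si–O bond, so the (R) carbinol is released with retention and the benzyl ethers stay.

Step 10
Reactants: 1 methyl (R)-3-hydroxybutanoate
Product: 16 methyl (R)-3-(benzyloxy)butanoate
Conditions: benzyl 2,2,2-trichloroacetimidate, TfOH (cat.), CH2Cl2/cyclohexane, 0 °C to rt
Reagents that add atoms: benzyl 2,2,2-trichloroacetimidate, N=C(OCc1ccccc1)C(Cl)(Cl)Cl
Why: Acid-catalysed imidate benzylation avoids base, so the β-hydroxy ester should be etherified without retro-aldol cleavage, elimination or loss of configuration.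

Step 11
Reactants: 16 methyl (R)-3-(benzyloxy)butanoate
Product: 17 (R)-3-(benzyloxy)-N-methoxy-N-methylbutanamide
Conditions: MeNH(OMe)·HCl (1.5 equiv), iPrMgCl (3 equiv), THF, −20 to 0 °C; cold 1 M HCl
Reagents that add atoms: N,O-dimethylhydroxylamine hydrochloride, CNOC.Cl
Why: Aminolysis of the ester by the magnesium amide of N,O-dimethylhydroxylamine (Weinreb amide formation) is fast below 0 °C, where the β-benzyloxy group is not eliminated.

Step 12
Reactants: 18 methyl 2,4-dihydroxy-6-methylbenzoate (methyl orsellinate)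
Product: 19 methyl 2,4-bis(benzyloxy)-6-methylbenzoate
Conditions: BnBr (2.5 equiv), K2CO3, DMF, 60 °C
Reagents that add atoms: benzyl bromide, BrCc1ccccc1
Why: Williamson etherification with warming should also alkylate the hydrogen-bonded ortho phenol.

Step 13
Reactants: 19 methyl 2,4-bis(benzyloxy)-6-methylbenzoate
Product: 20 2,4-bis(benzyloxy)-6-methylbenzoic acid
Conditions: KOH, MeOH/H2O, reflux; HCl
Reagents that add atoms: potassium hydroxide, [K+].[OH-]
Why: Saponification of the di-ortho-substituted benzoate needs forcing conditions, which are harmless here because only benzyl ethers are present.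

Step 14
Reactants: 21 (S)-butane-1,3-diol
Product: 22 (S)-4-(tert-butyldimethylsilyloxy)butan-2-ol
Conditions: TBSCl (1.0 equiv), imidazole, CH2Cl2, 0 °C
Reagents that add atoms: tert-butyldimethylsilyl chloride, CC(C)(C)[Si](C)(C)Cl
Why: Sterically controlled monosilylation should favour the primary hydroxyl of the 1,3-diol and leave the (S) carbinol free.

Step 15
Reactants: 20 2,4-bis(benzyloxy)-6-methylbenzoic acid; 22 (S)-4-(tert-butyldimethylsilyloxy)butan-2-ol
Product: 23 (R)-4-(tert-butyldimethylsilyloxy)butan-2-yl 2,4-bis(benzyloxy)-6-methylbenzoate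
Conditions: PPh3, DIAD, THF, 0 °C to rt
Reagents that add atoms: none
Why: In the Mitsunobu esterification the hindered acid acts only as the nucleophile, so its two ortho groups do not matter, and the SN2 displacement inverts the (S) carbinol to the (R) centre of the central unit.

Step 16
Reactants: 23 (R)-4-(tert-butyldimethylsilyloxy)butan-2-yl 2,4-bis(benzyloxy)-6-methylbenzoate; 17 (R)-3-(benzyloxy)-N-methoxy-N-methylbutanamide
Product: 26 (R)-4-(tert-butyldimethylsilyloxy)butan-2-yl 2,4-bis(benzyloxy)-6-[(R)-4-(benzyloxy)-2-oxopentyl]benzoate, via benzylic lithium species 24 (not isolated), via tetrahedral lithium adduct 25 (not isolated)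
Conditions: LiN(iPr)2 (1.15 equiv), THF, −78 °C; add 17, −78 °C; AcOH, −78 °C
Reagents that add atoms: none
Why: Lateral lithiation of the ortho-toluate followed by Weinreb ketone synthesis should stop at the ketone, because 25 persists until the cold acid quench, the secondary ester resists self-condensation, and the (R) centre of 17 takes no part.

Step 17
Reactants: 26 (R)-4-(tert-butyldimethylsilyloxy)butan-2-yl 2,4-bis(benzyloxy)-6-[(R)-4-(benzyloxy)-2-oxopentyl]benzoate
Product: 27 (R)-4-hydroxybutan-2-yl 2,4-bis(benzyloxy)-6-[(R)-4-(benzyloxy)-2-oxopentyl]benzoate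
Conditions: HF·pyridine, pyridine, THF, 0 °C to rt
Reagents that add atoms: none
Why: Buffered fluoride desilylation of the primary silyl ether avoids basic conditions, so the benzylic ketone is not enolised, the β-benzyloxy group is not eliminated, and the hindered benzoate should not migrate.

Step 18
Reactants: 27 (R)-4-hydroxybutan-2-yl 2,4-bis(benzyloxy)-6-[(R)-4-(benzyloxy)-2-oxopentyl]benzoate
Product: 29 (R)-3-({2,4-bis(benzyloxy)-6-[(R)-4-(benzyloxy)-2-oxopentyl]benzoyl}oxy)butanoic acid, via aldehyde 28 (not isolated)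
Conditions: TEMPO (cat.), PhI(OAc)2 (2.5 equiv), MeCN/H2O, rt
Reagents that add atoms: water, O
Why: The nitroxyl-catalysed oxidation takes the primary alcohol through the hydrate of 28 to the acid in a nearly neutral medium, so the β-acyloxy aldehyde should be consumed before it can eliminate.

Step 19
Reactants: 15 (R)-1-[3,5-bis(benzyloxy)phenyl]propan-2-ol; 29 (R)-3-({2,4-bis(benzyloxy)-6-[(R)-4-(benzyloxy)-2-oxopentyl]benzoyl}oxy)butanoic acid
Product: 30 penta-O-benzyl Hansforester K
Conditions: EDC·HCl (1.5 equiv), DMAP (0.2 equiv), CH2Cl2, 0 °C to rt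
Reagents that add atoms: none
Why: Steglich esterification of an unhindered aliphatic acid with a secondary alcohol forms only the acyl C–O bond, so all three centres are retained, and the low temperature and catalytic DMAP limit elimination of the β-acyloxy group.

Step 20
Reactants: 30 penta-O-benzyl Hansforester K
Product: 31 Hansforester K
Conditions: H2 (1 atm), Pd/C (10% palladium on carbon), EtOAc/EtOH, rt
Reagents that add atoms: none
Why: Neutral catalytic hydrogenolysis should cleave the four aryl benzyl ethers and the alkyl benzyl ether, while both esters, the ketone and the homobenzylic C–O bond are not benzylic C–O bonds and stay intact.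

## Compound list

1 | methyl (R)-3-hydroxybutanoate | COC(=O)C[C@@H](C)O | starting material
2 | methyl (R)-3-(tert-butyldimethylsilyloxy)butanoate | COC(=O)C[C@@H](C)O[Si](C)(C)C(C)(C)C | intermediate
3 | (R)-3-(tert-butyldimethylsilyloxy)butanal | O=CC[C@@H](C)O[Si](C)(C)C(C)(C)C | intermediate
4 | 1-(triphenylphosphoranylidene)propan-2-one | CC(=O)C=P(c1ccccc1)(c1ccccc1)c1ccccc1 | starting material
5 | (R,E)-6-(tert-butyldimethylsilyloxy)hept-3-en-2-one | C[C@H](C/C=C/C(C)=O)O[Si](C)(C)C(C)(C)C | intermediate
6 | dimethyl malonate | COC(=O)CC(=O)OC | starting material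
7 | dimethyl 2-[(2R)-2-(tert-butyldimethylsilyloxy)-6-oxoheptan-4-yl]malonate (C4 epimers) | COC(=O)C(C(=O)OC)C(CC(C)=O)C[C@@H](C)O[Si](C)(C)C(C)(C)C | intermediate
8 | methyl 6-[(R)-2-(tert-butyldimethylsilyloxy)propyl]-2,4-dioxocyclohexane-1-carboxylate | COC(=O)C1C(=O)CC(=O)CC1C[C@@H](C)O[Si](C)(C)C(C)(C)C | intermediate
9 | 6-[(R)-2-(tert-butyldimethylsilyloxy)propyl]-2,4-dioxocyclohexane-1-carboxylic acid | OC(=O)C1C(=O)CC(=O)CC1C[C@@H](C)O[Si](C)(C)C(C)(C)C | intermediate
10 | 5-[(R)-2-(tert-butyldimethylsilyloxy)propyl]cyclohexane-1,3-dione | O=C1CC(=O)CC(C[C@@H](C)O[Si](C)(C)C(C)(C)C)C1 | intermediate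
11 | 5-[(R)-2-(tert-butyldimethylsilyloxy)propyl]-1,3-bis(trimethylsilyloxy)cyclohexa-1,3-diene | C[Si](C)(C)OC1=CC(O[Si](C)(C)C)=CC(C[C@@H](C)O[Si](C)(C)C(C)(C)C)C1 | intermediate
12 | 1-[(R)-2-(tert-butyldimethylsilyloxy)propyl]-3,5-bis(trimethylsilyloxy)benzene | C[Si](C)(C)Oc1cc(O[Si](C)(C)C)cc(C[C@@H](C)O[Si](C)(C)C(C)(C)C)c1 | intermediate
13 | 5-[(R)-2-(tert-butyldimethylsilyloxy)propyl]benzene-1,3-diol | Oc1cc(O)cc(C[C@@H](C)O[Si](C)(C)C(C)(C)C)c1 | intermediate
14 | (R)-{[1-(3,5-bis(benzyloxy)phenyl)propan-2-yl]oxy}(tert-butyl)dimethylsilane | C[C@H](Cc1cc(OCc2ccccc2)cc(OCc2ccccc2)c1)O[Si](C)(C)C(C)(C)C | intermediate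
15 | (R)-1-[3,5-bis(benzyloxy)phenyl]propan-2-ol | C[C@H](Cc1cc(OCc2ccccc2)cc(OCc2ccccc2)c1)O | intermediate
16 | methyl (R)-3-(benzyloxy)butanoate | COC(=O)C[C@@H](C)OCc1ccccc1 | intermediate
17 | (R)-3-(benzyloxy)-N-methoxy-N-methylbutanamide | CON(C)C(=O)C[C@@H](C)OCc1ccccc1 | intermediate
18 | methyl 2,4-dihydroxy-6-methylbenzoate (methyl orsellinate) | COC(=O)c1c(C)cc(O)cc1O | starting material
19 | methyl 2,4-bis(benzyloxy)-6-methylbenzoate | COC(=O)c1c(C)cc(OCc2ccccc2)cc1OCc1ccccc1 | intermediate
20 | 2,4-bis(benzyloxy)-6-methylbenzoic acid | OC(=O)c1c(C)cc(OCc2ccccc2)cc1OCc1ccccc1 | intermediate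
21 | (S)-butane-1,3-diol | OCC[C@H](C)O | starting material
22 | (S)-4-(tert-butyldimethylsilyloxy)butan-2-ol | CC(C)(C)[Si](C)(C)OCC[C@H](C)O | intermediate
23 | (R)-4-(tert-butyldimethylsilyloxy)butan-2-yl 2,4-bis(benzyloxy)-6-methylbenzoate | CC(C)(C)[Si](C)(C)OCC[C@@H](C)OC(=O)c1c(C)cc(OCc2ccccc2)cc1OCc1ccccc1 | intermediate
24 | benzylic lithium species of 23 | CC(C)(C)[Si](C)(C)OCC[C@@H](C)OC(=O)c1c(C[Li])cc(OCc2ccccc2)cc1OCc1ccccc1 | intermediate
25 | tetrahedral lithium adduct of 24 to amide 17 | CC(C)(C)[Si](C)(C)OCC[C@@H](C)OC(=O)c1c(CC(O[Li])(N(C)OC)C[C@@H](C)OCc2ccccc2)cc(OCc2ccccc2)cc1OCc1ccccc1 | intermediate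
26 | (R)-4-(tert-butyldimethylsilyloxy)butan-2-yl 2,4-bis(benzyloxy)-6-[(R)-4-(benzyloxy)-2-oxopentyl]benzoate | CC(C)(C)[Si](C)(C)OCC[C@@H](C)OC(=O)c1c(CC(=O)C[C@@H](C)OCc2ccccc2)cc(OCc2ccccc2)cc1OCc1ccccc1 | intermediate
27 | (R)-4-hydroxybutan-2-yl 2,4-bis(benzyloxy)-6-[(R)-4-(benzyloxy)-2-oxopentyl]benzoate | OCC[C@@H](C)OC(=O)c1c(CC(=O)C[C@@H](C)OCc2ccccc2)cc(OCc2ccccc2)cc1OCc1ccccc1 | intermediate
28 | (R)-4-oxobutan-2-yl 2,4-bis(benzyloxy)-6-[(R)-4-(benzyloxy)-2-oxopentyl]benzoate | O=CC[C@@H](C)OC(=O)c1c(CC(=O)C[C@@H](C)OCc2ccccc2)cc(OCc2ccccc2)cc1OCc1ccccc1 | intermediate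
29 | (R)-3-({2,4-bis(benzyloxy)-6-[(R)-4-(benzyloxy)-2-oxopentyl]benzoyl}oxy)butanoic acid | OC(=O)C[C@@H](C)OC(=O)c1c(CC(=O)C[C@@H](C)OCc2ccccc2)cc(OCc2ccccc2)cc1OCc1ccccc1 | intermediate
30 | penta-O-benzyl Hansforester K | C[C@H](Cc1cc(OCc2ccccc2)cc(OCc2ccccc2)c1)OC(=O)C[C@@H](C)OC(=O)c1c(OCc2ccccc2)cc(OCc2ccccc2)cc1CC(=O)C[C@@H](C)OCc1ccccc1 | intermediate
31 | Hansforester K | C[C@H](Cc1cc(O)cc(O)c1)OC(=O)C[C@@H](C)OC(=O)c1c(O)cc(O)cc1CC(=O)C[C@@H](C)O | target

## Step count and risks

Total step count: 20.
Longest linear sequence: 11 steps (steps 1–9, 19 and 20, from methyl (R)-3-hydroxybutanoate 1).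

Steps most likely to fail:

**1. Step 4.**
- What may go wrong: methoxide may deprotonate the enone at C5 and trigger E1cB loss of the silyloxy group, or the Michael addition may revert before the ring closes.
- Fallback: it sets out from aldehyde 3 and comes back at keto ester 8, with the donor and acceptor roles exchanged.
- Aldehyde 3 is olefinated with methyl (triphenylphosphoranylidene)acetate to methyl (R,E)-5-(tert-butyldimethylsilyloxy)hex-2-enoate F1, whose γ-hydrogens are much less acidic than those of the enone.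
- Methyl acetoacetate and NaOMe in MeOH then add through the acetoacetate C2 to give dimethyl 2-acetyl-3-[(R)-2-(tert-butyldimethylsilyloxy)propyl]pentanedioate F2.
- The acetyl methyl carbon of F2 closes onto the distal ester, which should deliver the same ring 8.

**2. Step 7.**
- What may go wrong: the dienol ether may be protodesilylated back to the dione before hydride abstraction, may undergo cycloaddition with the quinone, or the electron-rich arene may be over-oxidised.
- Fallback: it sets out from dione 10 and comes back at dibenzyl ether 14, replacing quinone dehydrogenation by selenoxide elimination.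
- Mitsunobu O-alkylation of 10 with benzyl alcohol (PPh3, DIAD) gives 3-(benzyloxy)-5-[(R)-2-(tert-butyldimethylsilyloxy)propyl]cyclohex-2-en-1-one F3.
- Kinetic deprotonation at C6 with LiN(iPr)2 and trapping with PhSeCl gives 3-(benzyloxy)-6-(phenylselanyl)-5-[(R)-2-(tert-butyldimethylsilyloxy)propyl]cyclohex-2-en-1-one F4.
- H2O2 and pyridine convert F4 into 3-(benzyloxy)-6-(phenylseleninyl)-5-[(R)-2-(tert-butyldimethylsilyloxy)propyl]cyclohex-2-en-1-one F5.
- F5 undergoes syn elimination, and the dienone tautomerises to 3-(benzyloxy)-5-[(R)-2-(tert-butyldimethylsilyloxy)propyl]phenol F6.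
- Benzylation of F6 with BnBr and K2CO3 gives 14.

**3. Step 19.**
- What may go wrong: activating the carboxyl group acidifies the α-hydrogens, so E1cB loss of the ring C benzoate (crotonate formation) may outrun acylation of the secondary alcohol.
- Fallback: it sets out from alcohol 15 and comes back at 30. It activates the alcohol instead of the acid, with two inversions.
- Mitsunobu reaction of 15 with 4-nitrobenzoic acid gives (S)-1-[3,5-bis(benzyloxy)phenyl]propan-2-yl 4-nitrobenzoate F7.
- Methanolysis of F7 with K2CO3 gives (S)-1-[3,5-bis(benzyloxy)phenyl]propan-2-ol F8.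
- A second Mitsunobu reaction of F8 with acid 29, which reacts as its non-acidified carboxylate, inverts the centre back to (R) and gives 30.

## Further compounds

F1 | step 4 | methyl (R,E)-5-(tert-butyldimethylsilyloxy)hex-2-enoate | COC(=O)/C=C/C[C@@H](C)O[Si](C)(C)C(C)(C)C
F2 | step 4 | dimethyl 2-acetyl-3-[(R)-2-(tert-butyldimethylsilyloxy)propyl]pentanedioate | COC(=O)CC(C[C@@H](C)O[Si](C)(C)C(C)(C)C)C(C(C)=O)C(=O)OC
F3 | step 7 | 3-(benzyloxy)-5-[(R)-2-(tert-butyldimethylsilyloxy)propyl]cyclohex-2-en-1-one | O=C1C=C(OCc2ccccc2)CC(C[C@@H](C)O[Si](C)(C)C(C)(C)C)C1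
F4 | step 7 | 3-(benzyloxy)-6-(phenylselanyl)-5-[(R)-2-(tert-butyldimethylsilyloxy)propyl]cyclohex-2-en-1-one | O=C1C=C(OCc2ccccc2)CC(C[C@@H](C)O[Si](C)(C)C(C)(C)C)C1[Se]c1ccccc1
F5 | step 7 | 3-(benzyloxy)-6-(phenylseleninyl)-5-[(R)-2-(tert-butyldimethylsilyloxy)propyl]cyclohex-2-en-1-one | O=C1C=C(OCc2ccccc2)CC(C[C@@H](C)O[Si](C)(C)C(C)(C)C)C1[Se](=O)c1ccccc1
F6 | step 7 | 3-(benzyloxy)-5-[(R)-2-(tert-butyldimethylsilyloxy)propyl]phenol | Oc1cc(OCc2ccccc2)cc(C[C@@H](C)O[Si](C)(C)C(C)(C)C)c1
F7 | step 19 | (S)-1-[3,5-bis(benzyloxy)phenyl]propan-2-yl 4-nitrobenzoate | C[C@@H](Cc1cc(OCc2ccccc2)cc(OCc2ccccc2)c1)OC(=O)c1ccc(cc1)[N+](=O)[O-]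
F8 | step 19 | (S)-1-[3,5-bis(benzyloxy)phenyl]propan-2-ol | C[C@@H](Cc1cc(OCc2ccccc2)cc(OCc2ccccc2)c1)O
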